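**Retrosynthetic overview**

1. Target 12 (meso) ⇐ regiospecific hydration of the alkynyl carbinol diacetate 10. The undec‑1‑ynyl group is a masked undecanoyl group, so the ring ketone can be reduced before the side‑chain ketone exists.
2. 10 ⇐ acetylation, desilylation and Luche reduction (hydride anti to OTBS) of cyclopentenone 7, which already holds the quaternary carbinol and the trans O/O relationship.
3. 7 ⇐ ring contraction of the six‑membered 6‑silyloxy‑2‑alkynyl‑2H‑pyran‑3(6H)‑one 6 (O1, C2–C6) to the carbocycle C2–C6: Et3N, oxa‑6π ring opening, 4π conrotatory reclosure between C2 and C6.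
4. 6 ⇐ Achmatowicz oxidation and silylation of furyl propargylic alcohol 4 ⇐ furfural 2 + 1‑undecyne 1. Ring order: furan (bought) → pyranone (step 2) → cyclopentene (step 4), the only ring of the target.
5. Enabling feature: in ring 6 the C2–H lies between the C3 carbonyl, ring O1 and the alkyne, and C6 is a silyl acetal carbon bonded to O1. The C2 enolate is therefore a 3‑oxido‑2H‑pyran whose O1–C6 bond opens and whose termini C2 (ynone carbonyl) and C6 (silyl enol ether) reclose, O1 ending as the tertiary OH.

Key step: step 4

Remark: the target SMILES describes a meso compound (mirror plane through C(OH)(acyl) and the midpoint of C=C; the two CH(OAc) centres are R and S), so it has no enantiomer. The task is the relative configuration (both OAc cis to the undecanoyl group, trans to the tertiary OH); chiral intermediates are carried as racemates and their SMILES show one enantiomer.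

**Step 1**
Reactants: 1 1‑undecyne; 2 furfural
Product: 4 rac‑1‑(furan‑2‑yl)dodec‑2‑yn‑1‑ol, via lithium undec‑1‑yn‑1‑ide 3 (not isolated)
Conditions: n‑BuLi, THF, −78 °C; then 2, −78 → 0 °C; aq. NH4Cl
Reagents that add atoms: none
Why: Deprotonation of the terminal alkyne and 1,2‑addition of the lithium acetylide to the aldehyde should give the racemic furyl propargylic alcohol, whose stereocentre is erased in step 4, so no control is needed.

**Step 2**
Reactants: 4 rac‑1‑(furan‑2‑yl)dodec‑2‑yn‑1‑ol
Product: 5 6‑hydroxy‑2‑(undec‑1‑yn‑1‑yl)‑2H‑pyran‑3(6H)‑one (diastereomer mixture)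
Conditions: NBS, NaHCO3, NaOAc, THF/H2O (4:1), 0 °C
Reagents that add atoms: water, O
Why: Achmatowicz rearrangement: bromonium‑induced oxidative opening of the electron‑rich furan by water to the (Z)‑ene‑dione and hemiacetalisation by the carbinol oxygen should give the pyranone, the furan reacting far faster with NBS than the internal alkyne; the configurations at C2 and C6 need no control because both are erased in step 4.

**Step 3**
Reactants: 5 6‑hydroxy‑2‑(undec‑1‑yn‑1‑yl)‑2H‑pyran‑3(6H)‑one
Product: 6 6‑[(tert‑butyldimethylsilyl)oxy]‑2‑(undec‑1‑yn‑1‑yl)‑2H‑pyran‑3(6H)‑one (diastereomer mixture)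
Conditions: TBSCl, imidazole, CH2Cl2, 0 °C
Reagents that add atoms: tert‑butyldimethylsilyl chloride, CC(C)(C)[Si](C)(C)Cl
Why: Silylation of the anomeric hydroxyl (standard for Achmatowicz lactols) turns the hemiacetal into a silyl acetal with a poor leaving group, which blocks ring–chain tautomerism and oxidopyrylium formation and leaves electrocyclic opening as the outlet of the C2 enolate.

**Step 4**
Reactants: 6 6‑[(tert‑butyldimethylsilyl)oxy]‑2‑(undec‑1‑yn‑1‑yl)‑2H‑pyran‑3(6H)‑one
Product: 7 rac‑trans‑4‑[(tert‑butyldimethylsilyl)oxy]‑5‑hydroxy‑5‑(undec‑1‑yn‑1‑yl)cyclopent‑2‑en‑1‑one (OTBS trans to OH; cis to the alkyne)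
Conditions: Et3N, DMF, 0 °C → rt
Reagents that add atoms: none
Why: Et3N removes the C2–H (α to C3=O, on the carbon bearing ring O1 and the alkyne), the resulting 3‑oxido‑2H‑pyran opens by thermal oxa‑6π electrocyclic cleavage of the O1–C6 acetal bond to a silyloxy trienolate in which C2 is an ynone carbonyl, and the C6 enol‑ether terminus bonds to that carbonyl, so the six‑membered ring O1/C2–C6 contracts to the carbocycle C2–C6 with O1 expelled as the tertiary hydroxyl. The closest known reaction type is the amine‑mediated rearrangement of 6‑alkoxy‑ and 6‑silyloxy‑2H‑pyran‑3(6H)‑ones to trans‑4‑oxy‑5‑hydroxycyclopent‑2‑enones, the anionic counterpart of the Piancatelli rearrangement. The five‑membered ring closes by C2–C6 bond formation as a thermal 4π conrotatory electrocyclisation of the C2–C6 pentadienyl array (four π electrons, C2 acting as the cationic terminus), a helical geometry that avoids the strain of a planar 5‑(enolendo) aldol closure. Both new stereocentres (C4 and C5 of the enone) are set relative to each other in this closure: the bulky silyloxy group on C6 and the carbonyl oxygen on C2 (held syn to the enolate oxygen by the bridging ammonium ion) take the outside positions while H and the slim, cylindrical alkyne turn inside, so conrotation places OTBS trans to the new hydroxyl and cis to the alkyne. The step needs this torquoselectivity, which is secured by choosing the sterically minimal alkyne as acyl surrogate, and it needs ring opening to outrun propargyl–allenyl isomerisation of the C2 carbanion, which the unimolecular opening under aprotic conditions with little ammonium ion present should allow. Because both stereocentres of 6 are erased in the open‑chain enolate, the diastereomer mixture should converge on one racemic product.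

**Step 5**
Reactants: 7 rac‑trans‑4‑[(tert‑butyldimethylsilyl)oxy]‑5‑hydroxy‑5‑(undec‑1‑yn‑1‑yl)cyclopent‑2‑en‑1‑one
Product: 8 rac‑5‑[(tert‑butyldimethylsilyl)oxy]‑1‑(undec‑1‑yn‑1‑yl)cyclopent‑3‑ene‑1,2‑diol (secondary OH cis to OTBS; trans to tertiary OH)
Conditions: NaBH4, CeCl3·7H2O, MeOH, −78 °C
Reagents that add atoms: none
Why: Luche 1,2‑reduction in which hydride should add to the carbonyl face anti to the C4 silyloxy group and the cis‑disposed alkyne, i.e. from the face of the small tertiary OH (as in the cis‑selective Luche reduction of 4‑silyloxycyclopentenones), setting the new carbinol cis to OTBS and trans to the tertiary OH.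

**Step 6**
Reactants: 8 rac‑5‑[(tert‑butyldimethylsilyl)oxy]‑1‑(undec‑1‑yn‑1‑yl)cyclopent‑3‑ene‑1,2‑diol
Product: 9 meso‑1‑(undec‑1‑yn‑1‑yl)cyclopent‑3‑ene‑1,2,5‑triol (2‑OH and 5‑OH cis to the alkyne)
Conditions: TBAF, AcOH, THF, 0 °C → rt
Reagents that add atoms: none
Why: Fluoride cleaves the Si–O bond under acetic acid buffering, no stereocentre is touched and the product should be the meso triol (silyl ether cleavage).

**Step 7**
Reactants: 9 meso‑1‑(undec‑1‑yn‑1‑yl)cyclopent‑3‑ene‑1,2,5‑triol
Product: 10 meso‑2‑hydroxy‑2‑(undec‑1‑yn‑1‑yl)cyclopent‑4‑ene‑1,3‑diyl diacetate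
Conditions: Ac2O, pyridine, DMAP (cat.), CH2Cl2, 0 °C
Reagents that add atoms: acetic anhydride, CC(=O)OC(C)=O
Why: Acylation should distinguish the two secondary allylic hydroxyls from the hindered tertiary propargylic hydroxyl, which does not react with Ac2O/pyridine at 0 °C (selective esterification).

**Step 8**
Reactants: 10 meso‑2‑hydroxy‑2‑(undec‑1‑yn‑1‑yl)cyclopent‑4‑ene‑1,3‑diyl diacetate
Product: 12 meso‑2‑hydroxy‑2‑undecanoylcyclopent‑4‑ene‑1,3‑diyl diacetate (1R,3S; both OAc cis to the acyl group), via (Z)‑alkylidene cyclic carbonate 11 (not isolated)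
Conditions: AgOAc (10 mol %), DBU, CO2 (1 MPa), MeCN, rt; then H2O, CO2 (1 atm), 40 °C
Reagents that add atoms: carbon dioxide, O=C=O; water, O
Why: Silver‑catalysed carboxylative cyclisation of the tertiary propargylic alcohol (the carbonate formed from the alkoxide and CO2 adds 5‑exo‑dig and anti to the Ag‑activated alkyne) fixes oxygen on the proximal alkyne carbon, and hydrolysis with decarboxylation of the activated enol carbonate in the bicarbonate‑buffered medium should unveil the α‑hydroxy ketone without a new stereocentre and without touching the acetates (CO2‑mediated hydration of propargylic alcohols).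

**Compound list**

1 | 1‑undecyne | C#CCCCCCCCCC | starting material
2 | furfural (furan‑2‑carbaldehyde) | O=Cc1ccco1 | starting material
3 | lithium undec‑1‑yn‑1‑ide | [Li]C#CCCCCCCCCC | intermediate
4 | rac‑1‑(furan‑2‑yl)dodec‑2‑yn‑1‑ol | OC(C#CCCCCCCCCC)c1ccco1 | intermediate
5 | 6‑hydroxy‑2‑(undec‑1‑yn‑1‑yl)‑2H‑pyran‑3(6H)‑one, diastereomer mixture | O=C1C=CC(O)OC1C#CCCCCCCCCC | intermediate
6 | 6‑[(tert‑butyldimethylsilyl)oxy]‑2‑(undec‑1‑yn‑1‑yl)‑2H‑pyran‑3(6H)‑one, diastereomer mixture | O=C1C=CC(O[Si](C)(C)C(C)(C)C)OC1C#CCCCCCCCCC | intermediate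
7 | rac‑trans‑4‑[(tert‑butyldimethylsilyl)oxy]‑5‑hydroxy‑5‑(undec‑1‑yn‑1‑yl)cyclopent‑2‑en‑1‑one (OTBS trans to OH, cis to alkyne) | CCCCCCCCCC#C[C@@]1(O)[C@@H](O[Si](C)(C)C(C)(C)C)C=CC1=O | intermediate
8 | rac‑5‑[(tert‑butyldimethylsilyl)oxy]‑1‑(undec‑1‑yn‑1‑yl)cyclopent‑3‑ene‑1,2‑diol (2‑OH and OTBS cis to each other and to the alkyne) | CCCCCCCCCC#C[C@@]1(O)[C@@H](O[Si](C)(C)C(C)(C)C)C=C[C@H]1O | intermediate
9 | meso‑1‑(undec‑1‑yn‑1‑yl)cyclopent‑3‑ene‑1,2,5‑triol (secondary OH groups cis to the alkyne) | CCCCCCCCCC#C[C@@]1(O)[C@@H](O)C=C[C@H]1O | intermediate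
10 | meso‑2‑hydroxy‑2‑(undec‑1‑yn‑1‑yl)cyclopent‑4‑ene‑1,3‑diyl diacetate (OAc groups cis to the alkyne) | CCCCCCCCCC#C[C@@]1(O)[C@@H](OC(C)=O)C=C[C@H]1OC(C)=O | intermediate
11 | meso‑(Z)‑4‑decylidene‑2‑oxo‑1,3‑dioxaspiro[4.4]non‑7‑ene‑6,9‑diyl diacetate | CCCCCCCCC/C=C1\OC(=O)O[C@@]12[C@@H](OC(C)=O)C=C[C@H]2OC(C)=O | intermediate
12 | meso‑2‑hydroxy‑2‑undecanoylcyclopent‑4‑ene‑1,3‑diyl diacetate (1R,3S; OAc groups cis to the acyl group, trans to OH) | CCCCCCCCCCC(=O)[C@@]1(O)[C@@H](OC(C)=O)C=C[C@H]1OC(C)=O | target

Total step count: 8. Longest linear sequence: 8 steps (1 and 2 → 12).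

**Steps most likely to fail**

Step 4. The open‑chain enolate may close with the C2 carbonyl oxygen turned inward (opposite torquoselectivity), and proton transfer to the alkyne terminus (propargyl–allenyl isomerisation) may compete with ring opening. The fallback replaces reliance on torquoselectivity by stereochemical correction through inversion. It sets out from 6: the same ring contraction would then deliver mainly rac‑cis‑4‑[(tert‑butyldimethylsilyl)oxy]‑5‑hydroxy‑5‑(undec‑1‑yn‑1‑yl)cyclopent‑2‑en‑1‑one F1. Luche reduction anti to OTBS should give the all‑cis silyl ether rac‑5‑[(tert‑butyldimethylsilyl)oxy]‑1‑(undec‑1‑yn‑1‑yl)cyclopent‑3‑ene‑1,2‑diol F2, and TBAF/AcOH the all‑cis meso‑1‑(undec‑1‑yn‑1‑yl)cyclopent‑3‑ene‑1,2,5‑triol F3. A double Mitsunobu reaction (AcOH, PPh3, DIAD, THF) would then install both acetates with inversion at the two secondary allylic carbinols, the tertiary OH being inert, and the route is rejoined at 10.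

Step 8. Carbonate formation and cyclisation at the hindered tertiary alkoxide may be incomplete, and the amidine base may cleave or shift the acetates. The fallback hands regiocontrol to the substrate's own esters. It sets out from 10 and returns at 12 without a new isolated compound: gold(I)‑catalysed hydration under neutral conditions ((Ph3P)AuCl/AgSbF6, H2O, dioxane, rt), in which a cis‑disposed acetate carbonyl oxygen attacks the proximal alkyne carbon 6‑exo‑dig and water opens the resulting 1,3‑dioxan‑2‑ylium ion, returning the acetate to its oxygen and leaving the ketone at the proximal carbon.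

Step 5. Hydride may be delivered in part from the face carrying the silyloxy and alkynyl groups, eroding the 1,4‑cis selectivity. The fallback changes the control element from steric approach of an external hydride to intramolecular delivery. It sets out from 7 and returns at 8: Me4NBH(OAc)3 in MeCN/AcOH at −20 °C binds the tertiary hydroxyl and should transfer hydride to the carbonyl from that hydroxyl's own face, giving the same trans relationship between the new carbinol and the tertiary OH.

**Further compounds**

F1 | step 4 | rac‑cis‑4‑[(tert‑butyldimethylsilyl)oxy]‑5‑hydroxy‑5‑(undec‑1‑yn‑1‑yl)cyclopent‑2‑en‑1‑one (OTBS cis to OH) | CCCCCCCCCC#C[C@]1(O)[C@@H](O[Si](C)(C)C(C)(C)C)C=CC1=O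
F2 | step 4 | rac‑all‑cis‑5‑[(tert‑butyldimethylsilyl)oxy]‑1‑(undec‑1‑yn‑1‑yl)cyclopent‑3‑ene‑1,2‑diol (three oxygens cis) | CCCCCCCCCC#C[C@]1(O)[C@@H](O[Si](C)(C)C(C)(C)C)C=C[C@H]1O
F3 | step 4 | meso‑all‑cis‑1‑(undec‑1‑yn‑1‑yl)cyclopent‑3‑ene‑1,2,5‑triol (three hydroxyls cis) | CCCCCCCCCC#C[C@]1(O)[C@@H](O)C=C[C@H]1O
F0 | step 8 | none | none
F0 | step 5 | none | none
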